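**Assumption:** the SMILES is taken literally: a (7R,7'R,8S,8'S)-syringaresinol core whose two phenol oxygens carry erythro guaiacylglycerol β-ether units: unit E (7S,8R) on one side; unit B (7S,8R) on the other, whose own phenol oxygen carries the terminal unit A (7R,8S).

**Shorthand used in names:** SR = (1R,3aS,4R,6aS)-1,4-bis(4-hydroxy-3,5-dimethoxyphenyl)tetrahydro-1H,3H-furo[3,4-c]furan, phenol oxygens O-4 and O-4'. GBn = 4-benzyloxy-3-methoxyphenyl. Xs / Xr = (4S)- / (4R)-4-benzyl-2-oxo-1,3-oxazolidin-3-yl. TBS = tert-butyldimethylsilyl; TIPS = triisopropylsilyl. E* = (1S,2R)-1-(GBn)-1,3-bis(TBSO)propan-2-yl. ArB* = 4-{[(1R,2S)-1-(GBn)-1,3-bis(TBSO)propan-2-yl]oxy}-3-methoxyphenyl. In the side chains, propane C-1 is the aryl-bearing carbon (lignan C-7) and C-2 the aryloxy-bearing carbon (C-8).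

## Retrosynthetic overview

1. Global deprotection; the C-7–C-8 bonds of units E and B are cut by Evans boron aldol disconnections between (aryloxy)acetyl imides on the two core phenols and aldehydes 21 and 43. The syn aldol gives threo; a Mitsunobu inversion at C-7 then gives erythro.
2. Aldehyde 43 (unit A on a vanillin ring) comes from the same aldol/inversion sequence with the enantiomeric auxiliary on 4-hydroxy-3-methoxybenzonitrile (masked aldehyde).
3. The core, orthogonally protected (O-allyl / O-TIPS) SR, comes from acid-mediated double cycloetherification of a (2S,3S)-tetraol.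
4. The tetraol comes from a tandem Michael–aldol reaction of a lithiated syringyl dithiane, a (5S)-menthyloxybutenolide and a syringaldehyde ether, followed by unmasking and LiAlH4 reduction.
5. Ring order: the butenolide (from furfural) serves as a temporary chiral template and is opened by hydride; the two tetrahydrofuran rings of the furofuran are then closed together (step 9); no ring is formed afterwards.

## Route

**Fragment 1: differentiated core (steps 1–10)**

Step 1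
Reactants: 1 syringaldehyde (4-hydroxy-3,5-dimethoxybenzaldehyde)
Product: 2 2-(4-hydroxy-3,5-dimethoxyphenyl)-1,3-dithiane
Conditions: HS(CH2)3SH (1.1 equiv), BF3·OEt2 (0.2 equiv), CH2Cl2, 0 °C to rt
Reagents that add atoms: propane-1,3-dithiol SCCCS
Why: Lewis-acid-catalysed dithioacetalisation turns the aldehyde into a Corey–Seebach acyl-anion precursor; no stereocentre is formed.

Step 2
Reactants: 2 2-(4-hydroxy-3,5-dimethoxyphenyl)-1,3-dithiane
Product: 3 2-[3,5-dimethoxy-4-(triisopropylsilyloxy)phenyl]-1,3-dithiane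
Conditions: TIPSCl (1.3 equiv), imidazole (2.5 equiv), DMF, rt to 40 °C
Reagents that add atoms: chlorotriisopropylsilane CC(C)[Si](Cl)(C(C)C)C(C)C
Why: O-silylation gives a bulky aryl silyl ether that tolerates n-BuLi, LiAlH4 and mild acid and is later removed selectively by fluoride; no stereocentre is formed.

Step 3
Reactants: 1 syringaldehyde
Product: 4 4-allyloxy-3,5-dimethoxybenzaldehyde
Conditions: allyl bromide (1.3 equiv), K2CO3 (2 equiv), DMF, rt
Reagents that add atoms: allyl bromide C=CCBr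
Why: Williamson etherification installs the second, orthogonal phenol protecting group (removable later by zerovalent palladium in the presence of benzyl and silyl ethers); no stereocentre is formed.

Step 4
Reactants: 5 furfural
Product: 6 5-hydroxyfuran-2(5H)-one (racemic)
Conditions: O2, visible light, 3,7-bis(dimethylamino)phenothiazin-5-ium chloride (1 mol %), MeOH, rt
Reagents that add atoms: dioxygen O=O
Why: dye-sensitised photooxygenation ([4+2] cycloaddition of singlet oxygen to the furan) gives an endoperoxide that fragments in methanol with loss of the formyl carbon as methyl formate; the hemiacetal carbon is racemic and labile.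

Step 5
Reactants: 6 5-hydroxyfuran-2(5H)-one, 7 (+)-menthol
Product: 8 (5S)-5-{[(1S,2R,5S)-2-isopropyl-5-methylcyclohexyl]oxy}furan-2(5H)-one
Conditions: 7 (1.0 equiv), (1S)-(+)-camphor-10-sulfonic acid (5 mol %), toluene, reflux, Dean–Stark; crystallisation from petroleum ether at −20 °C, mother liquor re-equilibrated with the same acid and recrystallised
Reagents that add atoms: none
Why: acid-catalysed acetalisation gives both C-5 epimers, which interconvert under acid, and the (5S) epimer of the (+)-menthyl acetal crystallises (crystallisation-induced diastereomer selection, mirror image of the l-menthol series), which fixes C-5.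

Step 6
Reactants: 3 silyl-protected dithiane, 8 (5S)-menthyloxybutenolide, 4 4-allyloxy-3,5-dimethoxybenzaldehyde
Product: 11 (3R,4S,5S)-3-[(4-allyloxy-3,5-dimethoxyphenyl)(hydroxy)methyl]-4-{2-[3,5-dimethoxy-4-(triisopropylsilyloxy)phenyl]-1,3-dithian-2-yl}-5-[(1S,2R,5S)-menthyloxy]dihydrofuran-2(3H)-one (carbinol epimers), via 2-lithio-1,3-dithiane 9 (not isolated), via lithium lactone enolate 10 (not isolated)
Conditions: n-BuLi (1.05 equiv), THF, −78 to −20 °C, 30 min; 8 (1.0 equiv), −78 °C, 1 h; 4 (1.1 equiv), −78 °C, 2 h; AcOH (1.2 equiv), −78 °C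
Reagents that add atoms: none
Why: tandem Michael addition–aldol reaction: the lithiated dithiane adds 1,4 to the butenolide anti to the menthyloxy group (sets C-4 as S) and the resulting lactone enolate adds to aldehyde 4 anti to the new C-4 substituent (sets C-3 as R), while the carbinol centre forms as an epimer mixture that is erased in step 9.

Step 7
Reactants: 11 dithiane aldol lactone
Product: 12 (3R,4S,5S)-3-[(4-allyloxy-3,5-dimethoxyphenyl)(hydroxy)methyl]-4-[3,5-dimethoxy-4-(triisopropylsilyloxy)benzoyl]-5-[(1S,2R,5S)-menthyloxy]dihydrofuran-2(3H)-one (carbinol epimers)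
Conditions: MeI (10 equiv), CaCO3 (4 equiv), MeCN/H2O (4:1), 45 °C
Reagents that add atoms: water O
Why: alkylative dithioacetal hydrolysis (S-methylation, then attack of water on the thionium ion) unmasks the aryl ketone under near-neutral conditions that leave the allyl ether, silyl ether, acetal and the trans,trans ring stereocentres untouched.

Step 8
Reactants: 12 keto lactone
Product: 13 (2S,3S)-2-[(4-allyloxy-3,5-dimethoxyphenyl)(hydroxy)methyl]-3-{[3,5-dimethoxy-4-(triisopropylsilyloxy)phenyl](hydroxy)methyl}butane-1,4-diol (carbinol epimers)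
Conditions: LiAlH4 (6 equiv), THF, 0 °C to rt; then H2O, 15% NaOH, H2O
Reagents that add atoms: none
Why: hydride reduction of ketone and lactone, with collapse of the liberated menthyl hemiacetal to an aldehyde that is reduced as well, gives the tetraol and returns (+)-menthol; C-8 and C-8' (2S,3S) are untouched and the two carbinol centres are mixtures that do not matter.

Step 9
Reactants: 13 tetraol
Product: 14 4-O-allyl-4'-O-TIPS-SR
Conditions: (1S)-(+)-camphor-10-sulfonic acid (10 mol %), 4 Å molecular sieves, CH2Cl2 (0.01 M), 0 °C to rt; Et3N quench as soon as 13 is consumed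
Reagents that add atoms: none
Why: twofold acid-catalysed SN1 cycloetherification: each electron-rich benzylic carbinol ionises and is captured by the hydroxymethyl group of the other half anti to the neighbouring ring substituent, so both aryl groups should end up exo (7R,7'R) whatever the carbinol configuration was, as in pinoresinol-type biogenesis, with C-8/C-8' (8S,8'S) carried over from 13.

Step 10
Reactants: 14 4-O-allyl-4'-O-TIPS-SR
Product: 15 4-O-allyl-SR
Conditions: Bu4NF (1.1 equiv), THF, 0 °C, 20 min; AcOH (1.2 equiv)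
Reagents that add atoms: none
Why: fluoride-mediated desilylation cleaves the aryl silyl ether selectively and frees one of the two core phenols; no stereocentre is touched.

**Unit E on the core (steps 11–19)**

Step 11
Reactants: 16 (S)-4-benzyloxazolidin-2-one, 17 bromoacetyl bromide
Product: 19 (S)-4-benzyl-3-(bromoacetyl)oxazolidin-2-one, via N-lithio oxazolidinone 18 (not isolated)
Conditions: n-BuLi (1.0 equiv), THF, −78 °C; 17 (1.1 equiv), −78 to 0 °C
Reagents that add atoms: none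
Why: N-acylation of the lithiated oxazolidinone at the acyl bromide, which is far more electrophilic than the CH2Br carbon; the auxiliary stereocentre is untouched.

Step 12
Reactants: 15 4-O-allyl-SR, 19 (S)-bromoacetyl imide
Product: 20 4-O-allyl-4'-O-[2-oxo-2-(Xs)ethyl]-SR
Conditions: K2CO3 (1.5 equiv), acetone, rt to 40 °C
Reagents that add atoms: none
Why: Williamson etherification (SN2 of the phenoxide on the very reactive α-bromo imide) builds the (aryloxy)acetyl imide needed for the aldol; no stereocentre is formed.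

Step 13
Reactants: 20 core (aryloxy)acetyl imide, 21 4-benzyloxy-3-methoxybenzaldehyde
Product: 23 4-O-allyl-4'-O-[(2S,3R)-3-(GBn)-3-hydroxy-1-oxo-1-(Xs)propan-2-yl]-SR, via dibutylboron Z-enolate 22 (not isolated)
Conditions: Bu2BOTf (1.3 equiv), i-Pr2NEt (1.5 equiv), CH2Cl2, −78 to 0 °C; 21 (1.3 equiv), −78 to 0 °C; pH 7 phosphate buffer, MeOH, 30% H2O2, 0 °C
Reagents that add atoms: none
Why: Evans boron aldol reaction: the Z-enolate reacts with the aldehyde through a chair Zimmerman–Traxler transition state on the face opposite the benzyl group of the auxiliary, which forms the C-7–C-8 bond of unit E and sets the syn (2S,3R) pair, i.e. C-8 (R) as required and C-7 (R, threo) still to be inverted.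

Step 14
Reactants: 23 syn-aldol imide
Product: 24 4-O-allyl-4'-O-[(1R,2R)-1-(GBn)-1,3-dihydroxypropan-2-yl]-SR
Conditions: NaBH4 (4 equiv), THF/H2O (4:1), 0 °C to rt
Reagents that add atoms: none
Why: borohydride reduction of the exocyclic imide carbonyl (reductive removal of the auxiliary) gives the primary alcohol and returns the oxazolidinone without touching C-7 or C-8.

Step 15
Reactants: 24 threo diol
Product: 25 4-O-allyl-4'-O-[(1R,2R)-1-(GBn)-1-hydroxy-3-(TBSO)propan-2-yl]-SR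
Conditions: TBSCl (1.15 equiv), imidazole (2.5 equiv), CH2Cl2, 0 °C
Reagents that add atoms: tert-butyl(chloro)dimethylsilane CC(C)(C)[Si](C)(C)Cl
Why: chemoselective silylation of the primary hydroxyl over the hindered secondary benzylic one leaves only the C-7 hydroxyl free for inversion; no stereocentre is touched.

Step 16
Reactants: 25 threo mono-silyl ether
Product: 26 4-O-allyl-4'-O-[(1S,2R)-1-(GBn)-1-(4-nitrobenzoyloxy)-3-(TBSO)propan-2-yl]-SR
Conditions: 4-nitrobenzoic acid (3 equiv), PPh3 (3 equiv), DIAD (3 equiv), toluene, 0 °C to rt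
Reagents that add atoms: 4-nitrobenzoic acid O=C(O)c1ccc(cc1)[N+](=O)[O-]
Why: Mitsunobu esterification: SN2 displacement of the oxyphosphonium by 4-nitrobenzoate inverts C-7 from R to S and so turns the threo aldol stereochemistry into the erythro (7S,8R) pattern of unit E, the acidic nucleophile and non-polar solvent disfavouring ionisation of the benzylic centre.

Step 17
Reactants: 26 inverted 4-nitrobenzoate
Product: 27 4-O-allyl-4'-O-[(1S,2R)-1-(GBn)-1-hydroxy-3-(TBSO)propan-2-yl]-SR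
Conditions: K2CO3 (0.2 equiv), MeOH/THF (2:1), rt
Reagents that add atoms: none
Why: base-catalysed transesterification (methanolysis by acyl–oxygen cleavage) removes the 4-nitrobenzoate with retention at C-7 while the alkyl silyl ether survives.

Step 18
Reactants: 27 erythro alcohol
Product: 28 4-O-allyl-4'-O-[(1S,2R)-1-(GBn)-1,3-bis(TBSO)propan-2-yl]-SR
Conditions: TBSOTf (1.5 equiv), 2,6-lutidine (3 equiv), CH2Cl2, −78 to 0 °C
Reagents that add atoms: tert-butyldimethylsilyl trifluoromethanesulfonate CC(C)(C)[Si](C)(C)OS(=O)(=O)C(F)(F)F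
Why: silylation of the hindered secondary alcohol with the silyl triflate masks unit E completely for the second aldol sequence; no stereocentre is touched.

Step 19
Reactants: 28 fully protected unit-E allyl ether
Product: 29 4'-O-[(1S,2R)-1-(GBn)-1,3-bis(TBSO)propan-2-yl]-SR
Conditions: Pd(PPh3)4 (5 mol %), morpholine (10 equiv), THF, rt
Reagents that add atoms: none
Why: Tsuji–Trost deallylation: zerovalent palladium ionises the aryl allyl ether and morpholine traps the π-allyl complex, which frees the second core phenol without touching benzyl or silyl ethers.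

**Fragment 2: aldehyde carrying unit A (steps 20–28)**

Step 20
Reactants: 30 (R)-4-benzyloxazolidin-2-one, 17 bromoacetyl bromide
Product: 32 (R)-4-benzyl-3-(bromoacetyl)oxazolidin-2-one, via N-lithio oxazolidinone 31 (not isolated)
Conditions: n-BuLi (1.0 equiv), THF, −78 °C; 17 (1.1 equiv), −78 to 0 °C
Reagents that add atoms: none
Why: N-acylation of the lithiated oxazolidinone at the acyl bromide gives the enantiomeric glycolate-type reagent; the auxiliary stereocentre is untouched.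

Step 21
Reactants: 33 4-hydroxy-3-methoxybenzonitrile, 32 (R)-bromoacetyl imide
Product: 34 4-[2-oxo-2-(Xr)ethoxy]-3-methoxybenzonitrile
Conditions: K2CO3 (1.5 equiv), acetone, rt to 40 °C
Reagents that add atoms: none
Why: Williamson etherification of the phenoxide with the α-bromo imide, the nitrile serving as an aldehyde surrogate that is inert to enolisation and hydride in the following steps; no stereocentre is formed.

Step 22
Reactants: 34 nitrile (aryloxy)acetyl imide, 21 4-benzyloxy-3-methoxybenzaldehyde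
Product: 36 4-{[(2R,3S)-3-(GBn)-3-hydroxy-1-oxo-1-(Xr)propan-2-yl]oxy}-3-methoxybenzonitrile, via dibutylboron Z-enolate 35 (not isolated)
Conditions: Bu2BOTf (1.3 equiv), i-Pr2NEt (1.5 equiv), CH2Cl2, −78 to 0 °C; 21 (1.3 equiv), −78 to 0 °C; pH 7 phosphate buffer, MeOH, 30% H2O2, 0 °C
Reagents that add atoms: none
Why: Evans boron aldol reaction with the (R)-auxiliary: the Z-enolate adds through the Zimmerman–Traxler chair on the face opposite the auxiliary benzyl group, forming the C-7–C-8 bond of unit A and setting syn (2R,3S), i.e. C-8 (S) as required and C-7 (S, threo) still to be inverted.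

Step 23
Reactants: 36 syn-aldol imide
Product: 37 4-{[(1S,2S)-1-(GBn)-1,3-dihydroxypropan-2-yl]oxy}-3-methoxybenzonitrile
Conditions: NaBH4 (4 equiv), THF/H2O (4:1), 0 °C to rt
Reagents that add atoms: none
Why: borohydride reduction of the imide carbonyl (reductive auxiliary removal) gives the threo diol and spares the nitrile and both stereocentres.

Step 24
Reactants: 37 threo diol
Product: 38 4-{[(1S,2S)-1-(GBn)-1-hydroxy-3-(TBSO)propan-2-yl]oxy}-3-methoxybenzonitrile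
Conditions: TBSCl (1.15 equiv), imidazole (2.5 equiv), CH2Cl2, 0 °C
Reagents that add atoms: tert-butyl(chloro)dimethylsilane CC(C)(C)[Si](C)(C)Cl
Why: chemoselective silylation of the primary hydroxyl leaves only the benzylic C-7 hydroxyl free; no stereocentre is touched.

Step 25
Reactants: 38 threo mono-silyl ether
Product: 39 4-{[(1R,2S)-1-(GBn)-1-(4-nitrobenzoyloxy)-3-(TBSO)propan-2-yl]oxy}-3-methoxybenzonitrile
Conditions: 4-nitrobenzoic acid (3 equiv), PPh3 (3 equiv), DIAD (3 equiv), toluene, 0 °C to rt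
Reagents that add atoms: 4-nitrobenzoic acid O=C(O)c1ccc(cc1)[N+](=O)[O-]
Why: Mitsunobu esterification inverts C-7 from S to R by SN2 displacement of the oxyphosphonium, giving the erythro (7R,8S) configuration of unit A.

Step 26
Reactants: 39 inverted 4-nitrobenzoate
Product: 40 4-{[(1R,2S)-1-(GBn)-1-hydroxy-3-(TBSO)propan-2-yl]oxy}-3-methoxybenzonitrile
Conditions: K2CO3 (0.2 equiv), MeOH/THF (2:1), rt
Reagents that add atoms: none
Why: base-catalysed transesterification (methanolysis) cleaves the ester at the acyl carbon, so C-7 keeps its new R configuration, and the electron-rich aryl nitrile is inert at rt.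

Step 27
Reactants: 40 erythro alcohol
Product: 41 4-{[(1R,2S)-1-(GBn)-1,3-bis(TBSO)propan-2-yl]oxy}-3-methoxybenzonitrile
Conditions: TBSOTf (1.5 equiv), 2,6-lutidine (3 equiv), CH2Cl2, −78 to 0 °C
Reagents that add atoms: tert-butyldimethylsilyl trifluoromethanesulfonate CC(C)(C)[Si](C)(C)OS(=O)(=O)C(F)(F)F
Why: silylation of the secondary alcohol completes the protection of unit A for the hydride and boron chemistry that follows; no stereocentre is touched.

Step 28
Reactants: 41 bis-silylated nitrile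
Product: 43 4-{[(1R,2S)-1-(GBn)-1,3-bis(TBSO)propan-2-yl]oxy}-3-methoxybenzaldehyde, via N-aluminio aldimine 42 (not isolated)
Conditions: i-Bu2AlH (1.5 equiv), toluene, −78 °C; then aq. potassium sodium tartrate (KNaC4H4O6), rt
Reagents that add atoms: water O
Why: partial reduction of the nitrile: a single hydride transfer gives an N-aluminio imine that is stable at low temperature and hydrolyses to the aldehyde on work-up, with silyl and benzyl ethers and both stereocentres untouched.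

**Units B/A on the core and endgame (steps 29–36)**

Step 29
Reactants: 29 core mono-phenol carrying protected unit E, 19 (S)-bromoacetyl imide
Product: 44 4-O-[2-oxo-2-(Xs)ethyl]-4'-O-E*-SR
Conditions: K2CO3 (1.5 equiv), acetone, rt to 40 °C
Reagents that add atoms: none
Why: Williamson etherification of the second core phenoxide with the α-bromo imide; silyl ethers are stable to carbonate in acetone and no stereocentre is formed.

Step 30
Reactants: 44 core (aryloxy)acetyl imide, 43 aldehyde carrying unit A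
Product: 46 4-O-[(2S,3R)-3-(ArB*)-3-hydroxy-1-oxo-1-(Xs)propan-2-yl]-4'-O-E*-SR, via dibutylboron Z-enolate 45 (not isolated)
Conditions: Bu2BOTf (1.3 equiv), i-Pr2NEt (1.5 equiv), CH2Cl2, −78 to 0 °C; 43 (1.2 equiv), −78 to 0 °C; pH 7 phosphate buffer, MeOH, 30% H2O2, 0 °C
Reagents that add atoms: none
Why: Evans boron aldol reaction, the fragment-coupling step: auxiliary-controlled addition of the Z-enolate through the Zimmerman–Traxler chair forms the C-7–C-8 bond of unit B and sets syn (2S,3R), i.e. C-8 (R) as required and C-7 (R, threo) to be inverted, the remote stereocentres of 43 having no say.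

Step 31
Reactants: 46 syn-aldol imide
Product: 47 4-O-[(1R,2R)-1-(ArB*)-1,3-dihydroxypropan-2-yl]-4'-O-E*-SR
Conditions: NaBH4 (4 equiv), THF/H2O (4:1), 0 °C to rt
Reagents that add atoms: none
Why: borohydride reduction of the imide carbonyl (reductive auxiliary removal) gives the threo diol of unit B without touching any stereocentre or silyl ether.

Step 32
Reactants: 47 threo diol
Product: 48 4-O-[(1R,2R)-1-(ArB*)-1-hydroxy-3-(TBSO)propan-2-yl]-4'-O-E*-SR
Conditions: TBSCl (1.15 equiv), imidazole (2.5 equiv), CH2Cl2, 0 °C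
Reagents that add atoms: tert-butyl(chloro)dimethylsilane CC(C)(C)[Si](C)(C)Cl
Why: chemoselective silylation of the only primary hydroxyl leaves the C-7 hydroxyl of unit B as the single free alcohol; no stereocentre is touched.

Step 33
Reactants: 48 threo mono-alcohol
Product: 49 4-O-[(1S,2R)-1-(ArB*)-1-(4-nitrobenzoyloxy)-3-(TBSO)propan-2-yl]-4'-O-E*-SR
Conditions: 4-nitrobenzoic acid (3 equiv), PPh3 (3 equiv), DIAD (3 equiv), toluene, 0 °C to rt
Reagents that add atoms: 4-nitrobenzoic acid O=C(O)c1ccc(cc1)[N+](=O)[O-]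
Why: Mitsunobu esterification inverts C-7 of unit B from R to S by SN2 displacement of the oxyphosphonium, giving the erythro (7S,8R) configuration.

Step 34
Reactants: 49 inverted 4-nitrobenzoate
Product: 50 4-O-[(1S,2R)-1-(ArB*)-1-hydroxy-3-(TBSO)propan-2-yl]-4'-O-E*-SR
Conditions: K2CO3 (0.2 equiv), MeOH/THF (2:1), rt
Reagents that add atoms: none
Why: base-catalysed transesterification (methanolysis at the acyl carbon) frees the C-7 hydroxyl with retention, the five alkyl silyl ethers being stable.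

Step 35
Reactants: 50 fully assembled penta-silyl di-benzyl ether
Product: 51 di-O-benzyl ether of the target, 4-O-{(1S,2R)-1-[4-({(1R,2S)-1-(GBn)-1,3-dihydroxypropan-2-yl}oxy)-3-methoxyphenyl]-1,3-dihydroxypropan-2-yl}-4'-O-[(1S,2R)-1-(GBn)-1,3-dihydroxypropan-2-yl]-SR
Conditions: Bu4NF (10 equiv), AcOH (10 equiv), THF, rt to 40 °C
Reagents that add atoms: none
Why: fluoride-mediated desilylation, buffered with acetic acid, removes all five silyl ethers at silicon, so no C–O bond at a stereocentre is broken.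

Step 36
Reactants: 51 di-O-benzyl ether of the target
Product: 52 CNP0316493.2 (target)
Conditions: H2 (1 atm), 10% Pd/C, EtOAc/MeOH (1:1), rt, reaction stopped at full conversion
Reagents that add atoms: none
Why: catalytic hydrogenolysis cleaves the two aryl benzyl ethers much faster than the benzylic alcohols or the furofuran benzylic ethers under neutral conditions at 1 atm, and leaves all ten stereocentres as set.

## Compound list

1 | syringaldehyde (4-hydroxy-3,5-dimethoxybenzaldehyde) | COc1cc(C=O)cc(OC)c1O | starting material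
2 | 2-(4-hydroxy-3,5-dimethoxyphenyl)-1,3-dithiane | COc1cc(cc(OC)c1O)C1SCCCS1 | intermediate
3 | 2-[3,5-dimethoxy-4-(triisopropylsilyloxy)phenyl]-1,3-dithiane | COc1cc(cc(OC)c1O[Si](C(C)C)(C(C)C)C(C)C)C1SCCCS1 | intermediate
4 | 4-allyloxy-3,5-dimethoxybenzaldehyde | COc1cc(C=O)cc(OC)c1OCC=C | intermediate
5 | furfural (furan-2-carbaldehyde) | O=Cc1ccco1 | starting material
6 | 5-hydroxyfuran-2(5H)-one (racemic) | O=C1C=CC(O)O1 | intermediate
7 | (+)-menthol, (1S,2R,5S)-2-isopropyl-5-methylcyclohexan-1-ol | O[C@H]1C[C@@H](C)CC[C@@H]1C(C)C | starting material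
8 | (5S)-5-{[(1S,2R,5S)-2-isopropyl-5-methylcyclohexyl]oxy}furan-2(5H)-one | O=C1C=C[C@@H](O[C@H]2C[C@@H](C)CC[C@@H]2C(C)C)O1 | intermediate
9 | 2-lithio-2-[3,5-dimethoxy-4-(triisopropylsilyloxy)phenyl]-1,3-dithiane (not isolated) | [Li]C1(SCCCS1)c1cc(OC)c(O[Si](C(C)C)(C(C)C)C(C)C)c(OC)c1 | intermediate
10 | lithium enolate of the (4S,5S) Michael adduct, 4-(2-aryl-1,3-dithian-2-yl)-5-(menthyloxy)-4,5-dihydrofuran-2-olate (not isolated) | [Li]OC1=C[C@H](C2(SCCCS2)c2cc(OC)c(O[Si](C(C)C)(C(C)C)C(C)C)c(OC)c2)[C@@H](O[C@H]2C[C@@H](C)CC[C@@H]2C(C)C)O1 | intermediate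
11 | (3R,4S,5S)-3-[(4-allyloxy-3,5-dimethoxyphenyl)(hydroxy)methyl]-4-{2-[3,5-dimethoxy-4-(triisopropylsilyloxy)phenyl]-1,3-dithian-2-yl}-5-[(1S,2R,5S)-menthyloxy]dihydrofuran-2(3H)-one, carbinol epimers | O=C1O[C@H](O[C@H]2C[C@@H](C)CC[C@@H]2C(C)C)[C@@H](C2(SCCCS2)c2cc(OC)c(O[Si](C(C)C)(C(C)C)C(C)C)c(OC)c2)[C@@H]1C(O)c1cc(OC)c(OCC=C)c(OC)c1 | intermediate
12 | (3R,4S,5S)-3-[(4-allyloxy-3,5-dimethoxyphenyl)(hydroxy)methyl]-4-[3,5-dimethoxy-4-(triisopropylsilyloxy)benzoyl]-5-[(1S,2R,5S)-menthyloxy]dihydrofuran-2(3H)-one, carbinol epimers | O=C1O[C@H](O[C@H]2C[C@@H](C)CC[C@@H]2C(C)C)[C@@H](C(=O)c2cc(OC)c(O[Si](C(C)C)(C(C)C)C(C)C)c(OC)c2)[C@@H]1C(O)c1cc(OC)c(OCC=C)c(OC)c1 | intermediate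
13 | (2S,3S)-2-[(4-allyloxy-3,5-dimethoxyphenyl)(hydroxy)methyl]-3-{[3,5-dimethoxy-4-(triisopropylsilyloxy)phenyl](hydroxy)methyl}butane-1,4-diol, carbinol epimers | OC[C@@H](C(O)c1cc(OC)c(OCC=C)c(OC)c1)[C@@H](CO)C(O)c1cc(OC)c(O[Si](C(C)C)(C(C)C)C(C)C)c(OC)c1 | intermediate
14 | 4-O-allyl-4'-O-TIPS-SR, (1R,3aS,4R,6aS)-1-(4-allyloxy-3,5-dimethoxyphenyl)-4-[3,5-dimethoxy-4-(triisopropylsilyloxy)phenyl]tetrahydro-1H,3H-furo[3,4-c]furan | COc1cc(cc(OC)c1OCC=C)[C@@H]1OC[C@@H]2[C@H]1CO[C@H]2c1cc(OC)c(O[Si](C(C)C)(C(C)C)C(C)C)c(OC)c1 | intermediate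
15 | 4-O-allyl-SR | COc1cc(cc(OC)c1OCC=C)[C@@H]1OC[C@@H]2[C@H]1CO[C@H]2c1cc(OC)c(O)c(OC)c1 | intermediate
16 | (S)-4-benzyloxazolidin-2-one | O=C1N[C@@H](Cc2ccccc2)CO1 | starting material
17 | bromoacetyl bromide | BrCC(Br)=O | starting material
18 | N-lithio (S)-4-benzyloxazolidin-2-one (not isolated) | [Li]N1[C@@H](Cc2ccccc2)COC1=O | intermediate
19 | (S)-4-benzyl-3-(bromoacetyl)oxazolidin-2-one | O=C(CBr)N1[C@@H](Cc2ccccc2)COC1=O | intermediate
20 | 4-O-allyl-4'-O-[2-oxo-2-(Xs)ethyl]-SR | COc1cc(cc(OC)c1OCC=C)[C@@H]1OC[C@@H]2[C@H]1CO[C@H]2c1cc(OC)c(OCC(=O)N3[C@@H](Cc4ccccc4)COC3=O)c(OC)c1 | intermediate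
21 | 4-benzyloxy-3-methoxybenzaldehyde (O-benzylvanillin) | O=Cc1ccc(OCc2ccccc2)c(OC)c1 | starting material
22 | dibutylboron Z-enolate of 20, 4-O-allyl-4'-O-[(Z)-2-(dibutylboranyloxy)-2-(Xs)ethenyl]-SR (not isolated) | COc1cc(cc(OC)c1OCC=C)[C@@H]1OC[C@@H]2[C@H]1CO[C@H]2c1cc(OC)c(O/C=C(\OB(CCCC)CCCC)N3[C@@H](Cc4ccccc4)COC3=O)c(OC)c1 | intermediate
23 | 4-O-allyl-4'-O-[(2S,3R)-3-(GBn)-3-hydroxy-1-oxo-1-(Xs)propan-2-yl]-SR (syn aldol) | COc1cc(cc(OC)c1OCC=C)[C@@H]1OC[C@@H]2[C@H]1CO[C@H]2c1cc(OC)c(O[C@H](C(=O)N3[C@@H](Cc4ccccc4)COC3=O)[C@H](O)c3ccc(OCc4ccccc4)c(OC)c3)c(OC)c1 | intermediate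
24 | 4-O-allyl-4'-O-[(1R,2R)-1-(GBn)-1,3-dihydroxypropan-2-yl]-SR (threo) | COc1cc(cc(OC)c1OCC=C)[C@@H]1OC[C@@H]2[C@H]1CO[C@H]2c1cc(OC)c(O[C@H](CO)[C@H](O)c3ccc(OCc4ccccc4)c(OC)c3)c(OC)c1 | intermediate
25 | 4-O-allyl-4'-O-[(1R,2R)-1-(GBn)-1-hydroxy-3-(TBSO)propan-2-yl]-SR | COc1cc(cc(OC)c1OCC=C)[C@@H]1OC[C@@H]2[C@H]1CO[C@H]2c1cc(OC)c(O[C@H](CO[Si](C)(C)C(C)(C)C)[C@H](O)c3ccc(OCc4ccccc4)c(OC)c3)c(OC)c1 | intermediate
26 | 4-O-allyl-4'-O-[(1S,2R)-1-(GBn)-1-(4-nitrobenzoyloxy)-3-(TBSO)propan-2-yl]-SR | COc1cc(cc(OC)c1OCC=C)[C@@H]1OC[C@@H]2[C@H]1CO[C@H]2c1cc(OC)c(O[C@H](CO[Si](C)(C)C(C)(C)C)[C@@H](OC(=O)c3ccc(cc3)[N+](=O)[O-])c3ccc(OCc4ccccc4)c(OC)c3)c(OC)c1 | intermediate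
27 | 4-O-allyl-4'-O-[(1S,2R)-1-(GBn)-1-hydroxy-3-(TBSO)propan-2-yl]-SR (erythro) | COc1cc(cc(OC)c1OCC=C)[C@@H]1OC[C@@H]2[C@H]1CO[C@H]2c1cc(OC)c(O[C@H](CO[Si](C)(C)C(C)(C)C)[C@@H](O)c3ccc(OCc4ccccc4)c(OC)c3)c(OC)c1 | intermediate
28 | 4-O-allyl-4'-O-[(1S,2R)-1-(GBn)-1,3-bis(TBSO)propan-2-yl]-SR | COc1cc(cc(OC)c1OCC=C)[C@@H]1OC[C@@H]2[C@H]1CO[C@H]2c1cc(OC)c(O[C@H](CO[Si](C)(C)C(C)(C)C)[C@@H](O[Si](C)(C)C(C)(C)C)c3ccc(OCc4ccccc4)c(OC)c3)c(OC)c1 | intermediate
29 | 4'-O-[(1S,2R)-1-(GBn)-1,3-bis(TBSO)propan-2-yl]-SR (4-OH free) | COc1cc(cc(OC)c1O)[C@@H]1OC[C@@H]2[C@H]1CO[C@H]2c1cc(OC)c(O[C@H](CO[Si](C)(C)C(C)(C)C)[C@@H](O[Si](C)(C)C(C)(C)C)c3ccc(OCc4ccccc4)c(OC)c3)c(OC)c1 | intermediate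
30 | (R)-4-benzyloxazolidin-2-one | O=C1N[C@H](Cc2ccccc2)CO1 | starting material
31 | N-lithio (R)-4-benzyloxazolidin-2-one (not isolated) | [Li]N1[C@H](Cc2ccccc2)COC1=O | intermediate
32 | (R)-4-benzyl-3-(bromoacetyl)oxazolidin-2-one | O=C(CBr)N1[C@H](Cc2ccccc2)COC1=O | intermediate
33 | 4-hydroxy-3-methoxybenzonitrile | N#Cc1ccc(O)c(OC)c1 | starting material
34 | 4-[2-oxo-2-(Xr)ethoxy]-3-methoxybenzonitrile | N#Cc1ccc(OCC(=O)N2[C@H](Cc3ccccc3)COC2=O)c(OC)c1 | intermediate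
35 | dibutylboron Z-enolate of 34 (not isolated) | N#Cc1ccc(O/C=C(\OB(CCCC)CCCC)N2[C@H](Cc3ccccc3)COC2=O)c(OC)c1 | intermediate
36 | 4-{[(2R,3S)-3-(GBn)-3-hydroxy-1-oxo-1-(Xr)propan-2-yl]oxy}-3-methoxybenzonitrile (syn aldol) | N#Cc1ccc(O[C@@H](C(=O)N2[C@H](Cc3ccccc3)COC2=O)[C@@H](O)c2ccc(OCc3ccccc3)c(OC)c2)c(OC)c1 | intermediate
37 | 4-{[(1S,2S)-1-(GBn)-1,3-dihydroxypropan-2-yl]oxy}-3-methoxybenzonitrile (threo) | N#Cc1ccc(O[C@@H](CO)[C@@H](O)c2ccc(OCc3ccccc3)c(OC)c2)c(OC)c1 | intermediate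
38 | 4-{[(1S,2S)-1-(GBn)-1-hydroxy-3-(TBSO)propan-2-yl]oxy}-3-methoxybenzonitrile | N#Cc1ccc(O[C@@H](CO[Si](C)(C)C(C)(C)C)[C@@H](O)c2ccc(OCc3ccccc3)c(OC)c2)c(OC)c1 | intermediate
39 | 4-{[(1R,2S)-1-(GBn)-1-(4-nitrobenzoyloxy)-3-(TBSO)propan-2-yl]oxy}-3-methoxybenzonitrile | N#Cc1ccc(O[C@@H](CO[Si](C)(C)C(C)(C)C)[C@H](OC(=O)c2ccc(cc2)[N+](=O)[O-])c2ccc(OCc3ccccc3)c(OC)c2)c(OC)c1 | intermediate
40 | 4-{[(1R,2S)-1-(GBn)-1-hydroxy-3-(TBSO)propan-2-yl]oxy}-3-methoxybenzonitrile (erythro) | N#Cc1ccc(O[C@@H](CO[Si](C)(C)C(C)(C)C)[C@H](O)c2ccc(OCc3ccccc3)c(OC)c2)c(OC)c1 | intermediate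
41 | 4-{[(1R,2S)-1-(GBn)-1,3-bis(TBSO)propan-2-yl]oxy}-3-methoxybenzonitrile | N#Cc1ccc(O[C@@H](CO[Si](C)(C)C(C)(C)C)[C@H](O[Si](C)(C)C(C)(C)C)c2ccc(OCc3ccccc3)c(OC)c2)c(OC)c1 | intermediate
42 | N-(diisobutylaluminio)aldimine of 41 (not isolated) | CC(C)C[Al](CC(C)C)N=Cc1ccc(O[C@@H](CO[Si](C)(C)C(C)(C)C)[C@H](O[Si](C)(C)C(C)(C)C)c2ccc(OCc3ccccc3)c(OC)c2)c(OC)c1 | intermediate
43 | 4-{[(1R,2S)-1-(GBn)-1,3-bis(TBSO)propan-2-yl]oxy}-3-methoxybenzaldehyde | O=Cc1ccc(O[C@@H](CO[Si](C)(C)C(C)(C)C)[C@H](O[Si](C)(C)C(C)(C)C)c2ccc(OCc3ccccc3)c(OC)c2)c(OC)c1 | intermediate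
44 | 4-O-[2-oxo-2-(Xs)ethyl]-4'-O-E*-SR | COc1cc(cc(OC)c1OCC(=O)N3[C@@H](Cc4ccccc4)COC3=O)[C@@H]1OC[C@@H]2[C@H]1CO[C@H]2c1cc(OC)c(O[C@H](CO[Si](C)(C)C(C)(C)C)[C@@H](O[Si](C)(C)C(C)(C)C)c3ccc(OCc4ccccc4)c(OC)c3)c(OC)c1 | intermediate
45 | dibutylboron Z-enolate of 44 (not isolated) | COc1cc(cc(OC)c1O/C=C(\OB(CCCC)CCCC)N3[C@@H](Cc4ccccc4)COC3=O)[C@@H]1OC[C@@H]2[C@H]1CO[C@H]2c1cc(OC)c(O[C@H](CO[Si](C)(C)C(C)(C)C)[C@@H](O[Si](C)(C)C(C)(C)C)c3ccc(OCc4ccccc4)c(OC)c3)c(OC)c1 | intermediate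
46 | 4-O-[(2S,3R)-3-(ArB*)-3-hydroxy-1-oxo-1-(Xs)propan-2-yl]-4'-O-E*-SR (syn aldol) | COc1cc(cc(OC)c1O[C@H](C(=O)N3[C@@H](Cc4ccccc4)COC3=O)[C@H](O)c3ccc(O[C@@H](CO[Si](C)(C)C(C)(C)C)[C@H](O[Si](C)(C)C(C)(C)C)c4ccc(OCc5ccccc5)c(OC)c4)c(OC)c3)[C@@H]1OC[C@@H]2[C@H]1CO[C@H]2c1cc(OC)c(O[C@H](CO[Si](C)(C)C(C)(C)C)[C@@H](O[Si](C)(C)C(C)(C)C)c3ccc(OCc4ccccc4)c(OC)c3)c(OC)c1 | intermediate
47 | 4-O-[(1R,2R)-1-(ArB*)-1,3-dihydroxypropan-2-yl]-4'-O-E*-SR (threo) | COc1cc(cc(OC)c1O[C@H](CO)[C@H](O)c3ccc(O[C@@H](CO[Si](C)(C)C(C)(C)C)[C@H](O[Si](C)(C)C(C)(C)C)c4ccc(OCc5ccccc5)c(OC)c4)c(OC)c3)[C@@H]1OC[C@@H]2[C@H]1CO[C@H]2c1cc(OC)c(O[C@H](CO[Si](C)(C)C(C)(C)C)[C@@H](O[Si](C)(C)C(C)(C)C)c3ccc(OCc4ccccc4)c(OC)c3)c(OC)c1 | intermediate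
48 | 4-O-[(1R,2R)-1-(ArB*)-1-hydroxy-3-(TBSO)propan-2-yl]-4'-O-E*-SR | COc1cc(cc(OC)c1O[C@H](CO[Si](C)(C)C(C)(C)C)[C@H](O)c3ccc(O[C@@H](CO[Si](C)(C)C(C)(C)C)[C@H](O[Si](C)(C)C(C)(C)C)c4ccc(OCc5ccccc5)c(OC)c4)c(OC)c3)[C@@H]1OC[C@@H]2[C@H]1CO[C@H]2c1cc(OC)c(O[C@H](CO[Si](C)(C)C(C)(C)C)[C@@H](O[Si](C)(C)C(C)(C)C)c3ccc(OCc4ccccc4)c(OC)c3)c(OC)c1 | intermediate
49 | 4-O-[(1S,2R)-1-(ArB*)-1-(4-nitrobenzoyloxy)-3-(TBSO)propan-2-yl]-4'-O-E*-SR | COc1cc(cc(OC)c1O[C@H](CO[Si](C)(C)C(C)(C)C)[C@@H](OC(=O)c3ccc(cc3)[N+](=O)[O-])c3ccc(O[C@@H](CO[Si](C)(C)C(C)(C)C)[C@H](O[Si](C)(C)C(C)(C)C)c4ccc(OCc5ccccc5)c(OC)c4)c(OC)c3)[C@@H]1OC[C@@H]2[C@H]1CO[C@H]2c1cc(OC)c(O[C@H](CO[Si](C)(C)C(C)(C)C)[C@@H](O[Si](C)(C)C(C)(C)C)c3ccc(OCc4ccccc4)c(OC)c3)c(OC)c1 | intermediate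
50 | 4-O-[(1S,2R)-1-(ArB*)-1-hydroxy-3-(TBSO)propan-2-yl]-4'-O-E*-SR (erythro) | COc1cc(cc(OC)c1O[C@H](CO[Si](C)(C)C(C)(C)C)[C@@H](O)c3ccc(O[C@@H](CO[Si](C)(C)C(C)(C)C)[C@H](O[Si](C)(C)C(C)(C)C)c4ccc(OCc5ccccc5)c(OC)c4)c(OC)c3)[C@@H]1OC[C@@H]2[C@H]1CO[C@H]2c1cc(OC)c(O[C@H](CO[Si](C)(C)C(C)(C)C)[C@@H](O[Si](C)(C)C(C)(C)C)c3ccc(OCc4ccccc4)c(OC)c3)c(OC)c1 | intermediate
51 | di-O-benzyl ether of the target, 4-O-{(1S,2R)-1-[4-({(1R,2S)-1-(GBn)-1,3-dihydroxypropan-2-yl}oxy)-3-methoxyphenyl]-1,3-dihydroxypropan-2-yl}-4'-O-[(1S,2R)-1-(GBn)-1,3-dihydroxypropan-2-yl]-SR | COc1cc(cc(OC)c1O[C@H](CO)[C@@H](O)c3ccc(O[C@@H](CO)[C@H](O)c4ccc(OCc5ccccc5)c(OC)c4)c(OC)c3)[C@@H]1OC[C@@H]2[C@H]1CO[C@H]2c1cc(OC)c(O[C@H](CO)[C@@H](O)c3ccc(OCc4ccccc4)c(OC)c3)c(OC)c1 | intermediate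
52 | CNP0316493.2, 4-O-{(1S,2R)-1-[4-({(1R,2S)-1,3-dihydroxy-1-(4-hydroxy-3-methoxyphenyl)propan-2-yl}oxy)-3-methoxyphenyl]-1,3-dihydroxypropan-2-yl}-4'-O-[(1S,2R)-1,3-dihydroxy-1-(4-hydroxy-3-methoxyphenyl)propan-2-yl]-SR | COc1cc([C@@H](O)[C@H](CO)Oc2ccc([C@H](O)[C@@H](CO)Oc3c(OC)cc([C@@H]4OC[C@@H]5[C@H]4CO[C@H]5c4cc(OC)c(O[C@H](CO)[C@@H](O)c5ccc(O)c(OC)c5)c(OC)c4)cc3OC)cc2OC)ccc1O | target

## Step count and risks

Total step count: 36. Longest linear sequence: 23 steps (1 → 2 → 3 → 11 → 12 → 13 → 14 → 15 → 20 → 23 → 24 → 25 → 26 → 27 → 28 → 29 → 44 → 46 → 47 → 48 → 49 → 50 → 51 → 52).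

The three steps most likely to fail:

Step 9 (the acid-mediated double ring closure must be both regio- and stereoconvergent; C-7 epimers or 2,5-diaryltetrahydrofuran by-products are the danger). Fallback: set out from 13 and remove the silyl group first (Bu4NF, AcOH, THF, 0 °C) to give (2S,3S)-2-[(4-allyloxy-3,5-dimethoxyphenyl)(hydroxy)methyl]-3-[(4-hydroxy-3,5-dimethoxyphenyl)(hydroxy)methyl]butane-1,4-diol F1. Then close the rings biomimetically in dilute HCl in dioxane–water at rt, through the p-quinone methide of the free syringyl unit and the p-alkoxybenzyl cation of the other. This gives 15 directly, so the route is rejoined at 15 and steps 9 and 10 are skipped.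

Step 16 (Mitsunobu inversion at an electron-rich benzylic carbinol; elimination or partial loss of configuration by ionisation is possible, and the same risk recurs in steps 25 and 33). Fallback: set out from 25 and oxidise with Dess–Martin periodinane (NaHCO3, CH2Cl2, 0 °C) to the α-aryloxy ketone 4-O-allyl-4'-O-[(2R)-1-(GBn)-3-(TBSO)-1-oxopropan-2-yl]-SR F2. Reduce it at once under chelation control with Zn(BH4)2 (Et2O, −40 °C): hydride attacks the zinc chelate of the carbonyl and aryloxy oxygens from the face of the C-8 hydrogen and gives the erythro (7S,8R) alcohol 27, where the route is rejoined. Any threo isomer 25 is separated and recycled.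

Step 36 (hydrogenolysis of two benzyl ethers in a molecule with three free benzylic alcohols and two benzylic ring ethers; over-reduction at C-7 positions is the danger). Fallback: set out from 50 and reverse the order of the last two operations. Hydrogenolyse first (H2, Pd/C, EtOAc, rt), while the benzylic oxygens of units A and E are still silylated, to give the di-O-debenzylated pentakis-TBS ether F3. Then remove the five silyl groups with Et3N·3HF (THF, rt to 40 °C), which arrives directly at 52.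

## Further compounds

F1 | step 9 | (2S,3S)-2-[(4-allyloxy-3,5-dimethoxyphenyl)(hydroxy)methyl]-3-[(4-hydroxy-3,5-dimethoxyphenyl)(hydroxy)methyl]butane-1,4-diol (carbinol epimers) | OC[C@@H](C(O)c1cc(OC)c(OCC=C)c(OC)c1)[C@@H](CO)C(O)c1cc(OC)c(O)c(OC)c1
F2 | step 16 | α-aryloxy ketone 4-O-allyl-4'-O-[(2R)-1-(GBn)-3-(TBSO)-1-oxopropan-2-yl]-SR | COc1cc(cc(OC)c1OCC=C)[C@@H]1OC[C@@H]2[C@H]1CO[C@H]2c1cc(OC)c(O[C@H](CO[Si](C)(C)C(C)(C)C)C(=O)c3ccc(OCc4ccccc4)c(OC)c3)c(OC)c1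
F3 | step 36 | di-O-debenzylated pentakis-TBS ether (compound 50 with both GBn groups replaced by 4-hydroxy-3-methoxyphenyl) | COc1cc(cc(OC)c1O[C@H](CO[Si](C)(C)C(C)(C)C)[C@@H](O)c3ccc(O[C@@H](CO[Si](C)(C)C(C)(C)C)[C@H](O[Si](C)(C)C(C)(C)C)c4ccc(O)c(OC)c4)c(OC)c3)[C@@H]1OC[C@@H]2[C@H]1CO[C@H]2c1cc(OC)c(O[C@H](CO[Si](C)(C)C(C)(C)C)[C@@H](O[Si](C)(C)C(C)(C)C)c3ccc(O)c(OC)c3)c(OC)c1
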